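The dihydrofuran ring is cut at the C2–C3 bond. C3, the benzylic CH2, is traced back to the formyl carbon of a phloroglucinaldehyde; C2, the methine on O1, to the O–CH2 group of an ortho 2-methyl-2-silyloxypropyl ether. A chiral dirhodium carboxylate turns the aryl carbene, released below room temperature from an arenesulfonylhydrazone, into the ring by enantioselective 1,5 C–H insertion: one operation forms C2–C3, closes the five-membered ring and sets the 2S centre. The precursor is the sulfonylhydrazone of a 2,4-bis(silyloxy)-6-alkoxybenzaldehyde whose only oxygen-activated C–H bonds are the two enantiotopic ones to be told apart. The cinnamoyl arm is added afterwards at C5 by directed lithiation.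

Key step: step 6

Remarks on the chemistry (assumptions and design choices):
- Ring positions are numbered as in 2,3-dihydro-1-benzofuran (O1, C2, C3, C3a, C4 to C7, C7a).
- Catalyst: Rh2(PTAD)4 is used as the enantiomer that delivers the 2S product.
- Assumption: 2-(trifluoromethyl)benzenesulfonohydrazide is taken as a purchasable reagent.
- Precursor design: the hydrazone carries a 2-(trifluoromethyl)benzenesulfonyl group in place of the usual tosyl group, and NaH is the base. The diazo compound then forms below room temperature, and hot carbonate, which cleaves aryl silyl ethers and erodes enantiocontrol, is avoided.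
- Protecting groups: MOM serves for the epoxide alkylation, which silyl ethers would not survive. It is exchanged for silyl before step 6, because the O–CH2–O hydrogens of an ortho MOM group would be a competing 1,5 insertion site.

Step 1
Reactants: 1 2,4,6-trihydroxybenzaldehyde
Product: 2 2-hydroxy-4,6-bis(methoxymethoxy)benzaldehyde
Conditions: MOMCl (2.1 equiv), iPr2NEt, CH2Cl2, 0 °C → rt
Reagents that add atoms: chloromethyl methyl ether (MOMCl), COCCl
Why: O-alkylation of phenols with a chloromethyl ether (Williamson-type MOM protection) takes the para hydroxyl and one of the two equivalent ortho hydroxyls, while the last ortho hydroxyl is held in a hydrogen bond to the formyl group and reacts far more slowly, so the reaction should stop at the bis-ether.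

Step 2
Reactants: 2 2-hydroxy-4,6-bis(methoxymethoxy)benzaldehyde; 3 2,2-dimethyloxirane
Product: 4 2-(2-hydroxy-2-methylpropoxy)-4,6-bis(methoxymethoxy)benzaldehyde
Conditions: K2CO3 (0.5 equiv), DMF, 90 °C, sealed tube
Reagents that add atoms: none
Why: Base-mediated ring opening of an epoxide by a phenoxide (SN2 at the unsubstituted CH2 of the 2,2-disubstituted oxirane) should give the aryl 2-hydroxy-2-methylpropyl ether regioselectively, and MOM ethers and the non-enolisable aldehyde are stable to carbonate in DMF.

Step 3
Reactants: 4 2-(2-hydroxy-2-methylpropoxy)-4,6-bis(methoxymethoxy)benzaldehyde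
Product: 5 2,4-dihydroxy-6-(2-hydroxy-2-methylpropoxy)benzaldehyde
Conditions: HCl (1.25 M in MeOH), MeOH, 40 °C; then H2O
Reagents that add atoms: none
Why: Acid-catalysed transacetalisation cleaves both MOM ethers, the β-aryloxy tertiary alcohol is too electron-poor to ionise in dilute acid, and any aldehyde dimethyl acetal is hydrolysed in the aqueous work-up.

Step 4
Reactants: 5 2,4-dihydroxy-6-(2-hydroxy-2-methylpropoxy)benzaldehyde
Product: 7 2,4-bis(tert-butyldimethylsilyloxy)-6-[2-methyl-2-(triethylsilyloxy)propoxy]benzaldehyde, via bis-TBS alcohol 6 (not isolated)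
Conditions: TBSCl (2.3 equiv), imidazole, DMF, 0 °C → rt; then TESCl (1.5 equiv), DMAP (cat.), 40 °C
Reagents that add atoms: tert-butyldimethylsilyl chloride (TBSCl), CC(C)(C)[Si](C)(C)Cl; triethylsilyl chloride (TESCl), CC[Si](Cl)(CC)CC
Why: Chemoselective silyl ether formation: TBSCl with imidazole silylates only the two phenols, and TESCl with DMAP then caps the tertiary alcohol in the same flask, leaving no O–H bond and no oxygen-activated C–H bond other than the O–CH2 group.

Step 5
Reactants: 7 2,4-bis(tert-butyldimethylsilyloxy)-6-[2-methyl-2-(triethylsilyloxy)propoxy]benzaldehyde; 8 2-(trifluoromethyl)benzenesulfonohydrazide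
Product: 9 N'-[(E)-{2,4-bis(tert-butyldimethylsilyloxy)-6-[2-methyl-2-(triethylsilyloxy)propoxy]phenyl}methylidene]-2-(trifluoromethyl)benzenesulfonohydrazide
Conditions: THF, MgSO4, rt → 40 °C
Reagents that add atoms: none
Why: Condensation of an aldehyde with a sulfonyl hydrazide gives the (E)-N-sulfonylhydrazone, and the ortho-CF3 sulfonyl group is chosen because such hydrazone salts are known to release the diazo compound below room temperature.

Step 6
Reactants: 9 N'-[(E)-{2,4-bis(tert-butyldimethylsilyloxy)-6-[2-methyl-2-(triethylsilyloxy)propoxy]phenyl}methylidene]-2-(trifluoromethyl)benzenesulfonohydrazide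
Product: 12 (2S)-4,6-bis(tert-butyldimethylsilyloxy)-2-[2-(triethylsilyloxy)propan-2-yl]-2,3-dihydro-1-benzofuran, via hydrazone sodium salt 10 (not isolated), via aryldiazomethane 11 (not isolated)
Conditions: NaH (1.5 equiv), Rh2(PTAD)4 (2 mol %, enantiomer giving 2S), 4 Å MS, CH2Cl2 (0.01 M), −20 °C → rt
Reagents that add atoms: none
Why: Proposed new method: NaH converts 9 into sodium salt 10, which loses 2-(trifluoromethyl)benzenesulfinate (Bamford–Stevens fragmentation) to give aryldiazomethane 11; Rh2(PTAD)4, dirhodium tetrakis[(1-adamantyl)(N-phthalimido)acetate], a dimer of divalent rhodium, takes up 11 with loss of N2, and the electron-rich rhodium carbene inserts into a C–H bond of the ortho O–CH2 group through a concerted, asynchronous three-centre transition state with hydride-transfer character, the ether oxygen stabilising the positive charge that builds up at C2. The closest known reaction type is the enantioselective intramolecular 1,5 C–H insertion of hydrazone-derived donor carbenes into ether O–CH2 bonds on chiral dirhodium carboxylates, which gives 2-substituted 2,3-dihydrobenzofurans; an aldehyde-derived carbene flanked by two ortho oxygens and an insertion site next to a quaternary carbon have not been shown. The dihydrofuran ring is closed by C2–C3 bond formation across a 1,5 relationship (carbene carbon, C3a, C7a, O1, C2), the five-membered transition state being preferred over any larger one. C2 is set by the catalyst alone, whose chiral phthalimido carboxylate ligands distinguish the two enantiotopic hydrogens of the O–CH2 group. The step needs site selectivity and suppression of bimolecular carbene loss (azine and stilbene formation): all other oxygens carry silyl groups, so no other oxygen-activated C–H bond is in reach, the carbene has no β-hydrogen for a 1,2-shift, the two ortho substituents shield it, and the diazo compound is released slowly at high dilution.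

Step 7
Reactants: 12 (2S)-4,6-bis(tert-butyldimethylsilyloxy)-2-[2-(triethylsilyloxy)propan-2-yl]-2,3-dihydro-1-benzofuran
Product: 13 (2S)-2-(2-hydroxypropan-2-yl)-2,3-dihydro-1-benzofuran-4,6-diol
Conditions: TBAF (3.5 equiv), AcOH (3.5 equiv), THF, 0 °C → rt, under argon
Reagents that add atoms: none
Why: Fluoride-mediated desilylation, driven by Si–F bond formation, should remove the two aryl TBS groups and the tertiary TES group, acetic acid keeping the electron-rich phenols protonated, and the C2 ether stereocentre is not affected.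

Step 8
Reactants: 13 (2S)-2-(2-hydroxypropan-2-yl)-2,3-dihydro-1-benzofuran-4,6-diol
Product: 14 2-[(2S)-4,6-bis(methoxymethoxy)-2,3-dihydro-1-benzofuran-2-yl]propan-2-ol
Conditions: MOMCl (2.3 equiv), iPr2NEt, CH2Cl2, 0 °C → rt
Reagents that add atoms: chloromethyl methyl ether (MOMCl), COCCl
Why: MOM protection of the two phenols under amine base, the tertiary alcohol being much less reactive, installs the two chelating groups needed for directed ortho-metalation.

Step 9
Reactants: 15 4-hydroxycinnamic acid
Product: 16 (2E)-3-(4-hydroxyphenyl)-N-methoxy-N-methylprop-2-enamide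
Conditions: MeNH(OMe)·HCl, EDC·HCl, HOBt (cat.), N-methylmorpholine, DMF, 0 °C → rt
Reagents that add atoms: N,O-dimethylhydroxylamine hydrochloride, CNOC.Cl
Why: Carbodiimide amide coupling through the HOBt active ester (Weinreb amide formation) should tolerate the free phenol, which is a far poorer nucleophile than the hydroxylamine.

Step 10
Reactants: 16 (2E)-3-(4-hydroxyphenyl)-N-methoxy-N-methylprop-2-enamide
Product: 17 (2E)-N-methoxy-3-[4-(methoxymethoxy)phenyl]-N-methylprop-2-enamide
Conditions: MOMCl (1.3 equiv), iPr2NEt, CH2Cl2, 0 °C → rt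
Reagents that add atoms: chloromethyl methyl ether (MOMCl), COCCl
Why: MOM protection of the phenol removes the acidic proton ahead of the organolithium step and matches the groups to be cleaved at the end.

Step 11
Reactants: 14 2-[(2S)-4,6-bis(methoxymethoxy)-2,3-dihydro-1-benzofuran-2-yl]propan-2-ol; 17 (2E)-N-methoxy-3-[4-(methoxymethoxy)phenyl]-N-methylprop-2-enamide
Product: 20 (2E)-1-[(2S)-2-(2-hydroxypropan-2-yl)-4,6-bis(methoxymethoxy)-2,3-dihydro-1-benzofuran-5-yl]-3-[4-(methoxymethoxy)phenyl]prop-2-en-1-one, via aryllithium 18 (not isolated), via tetrahedral adduct 19 (not isolated)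
Conditions: n-BuLi (2.2 equiv), THF, 0 °C → rt; then 17, −78 → 0 °C; aq. NH4Cl
Reagents that add atoms: none
Why: Directed ortho-metalation and Weinreb ketone synthesis: one equivalent of n-BuLi forms the lithium alkoxide and the second lithiates C5, the only ring position flanked by two chelating OMOM groups, and the aryllithium adds 1,2 to the amide to give a chelated tetrahedral adduct that releases the enone only on work-up, so that no second addition occurs.

Step 12
Reactants: 20 (2E)-1-[(2S)-2-(2-hydroxypropan-2-yl)-4,6-bis(methoxymethoxy)-2,3-dihydro-1-benzofuran-5-yl]-3-[4-(methoxymethoxy)phenyl]prop-2-en-1-one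
Product: 21 (2E)-1-[(2S)-4,6-dihydroxy-2-(2-hydroxypropan-2-yl)-2,3-dihydro-1-benzofuran-5-yl]-3-(4-hydroxyphenyl)prop-2-en-1-one
Conditions: HCl (1.25 M in MeOH), MeOH, 0 °C → rt, stopped at full conversion
Reagents that add atoms: none
Why: Acid-catalysed transacetalisation removes the three MOM groups, those next to the ketone fastest since the freed phenols hydrogen-bond to the carbonyl, and short exposure at or below room temperature is chosen to limit cyclisation to the flavanone; C2 and the E alkene are not touched.

Compound list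
1 | 2,4,6-trihydroxybenzaldehyde | O=Cc1c(O)cc(O)cc1O | starting material
2 | 2-hydroxy-4,6-bis(methoxymethoxy)benzaldehyde | O=Cc1c(O)cc(OCOC)cc1OCOC | intermediate
3 | 2,2-dimethyloxirane | CC1(C)CO1 | starting material
4 | 2-(2-hydroxy-2-methylpropoxy)-4,6-bis(methoxymethoxy)benzaldehyde | O=Cc1c(OCC(C)(C)O)cc(OCOC)cc1OCOC | intermediate
5 | 2,4-dihydroxy-6-(2-hydroxy-2-methylpropoxy)benzaldehyde | O=Cc1c(OCC(C)(C)O)cc(O)cc1O | intermediate
6 | 2,4-bis(tert-butyldimethylsilyloxy)-6-(2-hydroxy-2-methylpropoxy)benzaldehyde (not isolated) | O=Cc1c(OCC(C)(C)O)cc(O[Si](C)(C)C(C)(C)C)cc1O[Si](C)(C)C(C)(C)C | intermediate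
7 | 2,4-bis(tert-butyldimethylsilyloxy)-6-[2-methyl-2-(triethylsilyloxy)propoxy]benzaldehyde | O=Cc1c(OCC(C)(C)O[Si](CC)(CC)CC)cc(O[Si](C)(C)C(C)(C)C)cc1O[Si](C)(C)C(C)(C)C | intermediate
8 | 2-(trifluoromethyl)benzenesulfonohydrazide | NNS(=O)(=O)c1ccccc1C(F)(F)F | starting material
9 | N'-[(E)-{2,4-bis(tert-butyldimethylsilyloxy)-6-[2-methyl-2-(triethylsilyloxy)propoxy]phenyl}methylidene]-2-(trifluoromethyl)benzenesulfonohydrazide | FC(F)(F)c1ccccc1S(=O)(=O)N/N=C/c1c(OCC(C)(C)O[Si](CC)(CC)CC)cc(O[Si](C)(C)C(C)(C)C)cc1O[Si](C)(C)C(C)(C)C | intermediate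
10 | sodium salt of hydrazone 9 (not isolated) | [Na+].FC(F)(F)c1ccccc1S(=O)(=O)[N-]/N=C/c1c(OCC(C)(C)O[Si](CC)(CC)CC)cc(O[Si](C)(C)C(C)(C)C)cc1O[Si](C)(C)C(C)(C)C | intermediate
11 | [2,4-bis(tert-butyldimethylsilyloxy)-6-(2-methyl-2-triethylsilyloxypropoxy)phenyl]diazomethane (not isolated) | [N-]=[N+]=Cc1c(OCC(C)(C)O[Si](CC)(CC)CC)cc(O[Si](C)(C)C(C)(C)C)cc1O[Si](C)(C)C(C)(C)C | intermediate
12 | (2S)-4,6-bis(tert-butyldimethylsilyloxy)-2-[2-(triethylsilyloxy)propan-2-yl]-2,3-dihydro-1-benzofuran | CC[Si](CC)(CC)OC(C)(C)[C@@H]1Cc2c(O[Si](C)(C)C(C)(C)C)cc(O[Si](C)(C)C(C)(C)C)cc2O1 | intermediate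
13 | (2S)-2-(2-hydroxypropan-2-yl)-2,3-dihydro-1-benzofuran-4,6-diol | CC(C)(O)[C@@H]1Cc2c(O)cc(O)cc2O1 | intermediate
14 | 2-[(2S)-4,6-bis(methoxymethoxy)-2,3-dihydro-1-benzofuran-2-yl]propan-2-ol | CC(C)(O)[C@@H]1Cc2c(OCOC)cc(OCOC)cc2O1 | intermediate
15 | 4-hydroxycinnamic acid | O=C(O)/C=C/c1ccc(O)cc1 | starting material
16 | (2E)-3-(4-hydroxyphenyl)-N-methoxy-N-methylprop-2-enamide | CON(C)C(=O)/C=C/c1ccc(O)cc1 | intermediate
17 | (2E)-N-methoxy-3-[4-(methoxymethoxy)phenyl]-N-methylprop-2-enamide | CON(C)C(=O)/C=C/c1ccc(OCOC)cc1 | intermediate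
18 | C5-lithio derivative of 14 as its lithium alkoxide (not isolated) | [Li]OC(C)(C)[C@@H]1Cc2c(OCOC)c([Li])c(OCOC)cc2O1 | intermediate
19 | lithium hemiaminal alkoxide formed from 18 and 17, tetrahedral adduct (not isolated) | [Li]OC(C)(C)[C@@H]1Cc2c(OCOC)c(C(O[Li])(/C=C/c3ccc(OCOC)cc3)N(C)OC)c(OCOC)cc2O1 | intermediate
20 | (2E)-1-[(2S)-2-(2-hydroxypropan-2-yl)-4,6-bis(methoxymethoxy)-2,3-dihydro-1-benzofuran-5-yl]-3-[4-(methoxymethoxy)phenyl]prop-2-en-1-one | CC(C)(O)[C@@H]1Cc2c(OCOC)c(C(=O)/C=C/c3ccc(OCOC)cc3)c(OCOC)cc2O1 | intermediate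
21 | (2E)-1-[(2S)-4,6-dihydroxy-2-(2-hydroxypropan-2-yl)-2,3-dihydro-1-benzofuran-5-yl]-3-(4-hydroxyphenyl)prop-2-en-1-one | CC(C)(O)[C@@H]1Cc2c(O)c(C(=O)/C=C/c3ccc(O)cc3)c(O)cc2O1 | target

Total step count: 12.
Longest linear sequence: 10 steps (steps 1 to 8, 11 and 12); the amide fragment takes 2 steps (9 and 10).

Steps most likely to fail

1. Step 6 (proposed new method). The insertion may be slow at the hindered O–CH2 group next to the quaternary carbon. The carbene could then be lost by bimolecular coupling with the diazo compound (azine or stilbene formation), or the two enantiotopic hydrogens could be poorly distinguished. The fallback uses known chemistry, sets out from 2 and comes back at 14. Rap–Stoermer annulation of 2 with chloroacetone (K2CO3, DMF, 80 °C) should give 1-[4,6-bis(methoxymethoxy)-1-benzofuran-2-yl]ethan-1-one F1. Addition of MeMgBr (THF, 0 °C) should give 2-[4,6-bis(methoxymethoxy)-1-benzofuran-2-yl]propan-2-ol F2. Enantioselective hydrogenation of the furan C2=C3 bond with a chiral ruthenium N-heterocyclic carbene catalyst should then give 14 directly. The catalyst is formed from Ru(cod)(2-methylallyl)2, the C2-symmetric imidazolinium salt SINpEt·HBF4 and KOtBu, used under H2 pressure in hexane at rt, with the ligand enantiomer chosen for 2S. Steps 2 to 8 are then not needed.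

2. Step 11. The hindered, doubly chelated aryllithium may add in conjugate fashion to the cinnamoyl amide, or acyl transfer may be slow enough for proton transfer to compete. The fallback sets out from 14 and comes back at 20. The same lithiation (n-BuLi, THF, 0 °C) is quenched with the small, non-conjugated N-methoxy-N-methylacetamide to give 1-[(2S)-2-(2-hydroxypropan-2-yl)-4,6-bis(methoxymethoxy)-2,3-dihydro-1-benzofuran-5-yl]ethan-1-one F3. 4-Hydroxybenzaldehyde is protected with MOMCl and iPr2NEt to give 4-(methoxymethoxy)benzaldehyde F4. Claisen–Schmidt condensation of the two (KOH, EtOH, rt) should then give the E enone 20.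

3. Step 12. While the MOM groups are cleaved, the freed ortho hydroxyls may add to the enone under acid catalysis (intramolecular oxa-Michael addition, chalcone-to-flavanone cyclisation). The fallback sets out from 20 and comes back at 21. The acid treatment is run to completion (HCl, MeOH, 50 °C) without trying to stop the cyclisation, so that the material collects as two regioisomeric flavanones, each a mixture of epimers at the new aryl-bearing carbon. These are (2S)-4-hydroxy-2-(2-hydroxypropan-2-yl)-7-(4-hydroxyphenyl)-2,3,6,7-tetrahydro-5H-furo[3,2-g]chromen-5-one F5 and (8S)-5-hydroxy-8-(2-hydroxypropan-2-yl)-2-(4-hydroxyphenyl)-2,3,8,9-tetrahydro-4H-furo[2,3-h]chromen-4-one F6. The pyranone ring of both is then opened with aqueous KOH (rt, argon), the known retro-oxa-Michael isomerisation of flavanones to chalcone phenolates. Cold acidification should give 21.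

Further compounds
F1 | step 6 | 1-[4,6-bis(methoxymethoxy)-1-benzofuran-2-yl]ethan-1-one | CC(=O)c1cc2c(OCOC)cc(OCOC)cc2o1
F2 | step 6 | 2-[4,6-bis(methoxymethoxy)-1-benzofuran-2-yl]propan-2-ol | CC(C)(O)c1cc2c(OCOC)cc(OCOC)cc2o1
F3 | step 11 | 1-[(2S)-2-(2-hydroxypropan-2-yl)-4,6-bis(methoxymethoxy)-2,3-dihydro-1-benzofuran-5-yl]ethan-1-one | CC(C)(O)[C@@H]1Cc2c(OCOC)c(C(C)=O)c(OCOC)cc2O1
F4 | step 11 | 4-(methoxymethoxy)benzaldehyde | COCOc1ccc(C=O)cc1
F5 | step 12 | (2S)-4-hydroxy-2-(2-hydroxypropan-2-yl)-7-(4-hydroxyphenyl)-2,3,6,7-tetrahydro-5H-furo[3,2-g]chromen-5-one, mixture of C7 epimers | CC(C)(O)[C@@H]1Cc2c(O1)cc1OC(c3ccc(O)cc3)CC(=O)c1c2O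
F6 | step 12 | (8S)-5-hydroxy-8-(2-hydroxypropan-2-yl)-2-(4-hydroxyphenyl)-2,3,8,9-tetrahydro-4H-furo[2,3-h]chromen-4-one, mixture of C2 epimers | CC(C)(O)[C@@H]1Cc2c(O1)cc(O)c1C(=O)CC(c3ccc(O)cc3)Oc12
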